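**Assumptions:** Umbilicaric acid has no stereocentres, so "single enantiomer" does not apply. I assume methyl orsellinate and orsellinic acid are purchasable.

## Retrosynthetic overview
- Target **10** comes from one global hydrogenolysis of the benzyl ether and benzyl ester of tridepside **9**.
- **9** comes from a TFAA-mediated depside coupling of the A–B acid **7** with benzyl orsellinate **8** (ring C).
- **7** is the bold key step. The central ring B is used as unprotected orsellinic acid **6**, and its 4-phenoxide is acylated selectively by the hindered acid chloride **5** in aqueous base. The 2-OH is H-bond-chelated and the carboxylate is non-nucleophilic, so no protecting groups are needed on ring B.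
- **5** is made from methyl orsellinate **1** by 4-O-benzylation, 2-O-methylation, hydrolysis and acid-chloride formation.
- No aromatic ring is formed in this route. All three rings come pre-built as orsellinate units.

## Forward route

**Step 1**
Reactants: **1** methyl orsellinate (methyl 2,4-dihydroxy-6-methylbenzoate)
Product: **2** methyl 4-(benzyloxy)-2-hydroxy-6-methylbenzoate
Conditions: BnBr (1.05 equiv), K2CO3, acetone, reflux
Reagents that add atoms: benzyl bromide, BrCc1ccccc1
Why: The 4-OH is more acidic and unchelated, while the 2-OH is locked in an H-bond with the ester C=O, so Williamson O-benzylation is regioselective for C4.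

**Step 2**
Reactants: **2**
Product: **3** methyl 4-(benzyloxy)-2-methoxy-6-methylbenzoate
Conditions: MeI (3 equiv), K2CO3, DMF, 60 °C
Reagents that add atoms: methyl iodide, CI
Why: Only the chelated 2-OH remains, and a polar aprotic solvent with mild heating drives its O-methylation (Williamson).

**Step 3**
Reactants: **3**
Product: **4** 4-(benzyloxy)-2-methoxy-6-methylbenzoic acid
Conditions: KOH, EtOH/H2O 1:1, reflux, 24 h; then HCl to pH 2
Reagents that add atoms: water (hydroxide/water supplies the acid O–H), O
Why: Saponification (BAc2) of the 2,6-disubstituted ester is slow but feasible under forcing conditions, and the benzyl ether is base-stable.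

**Step 4**
Reactants: **4**
Product: **5** 4-(benzyloxy)-2-methoxy-6-methylbenzoyl chloride
Conditions: (COCl)2 (1.5 equiv), cat. DMF, CH2Cl2, 0 °C to rt, 2 h; evaporate and use crude
Reagents that add atoms: oxalyl chloride, ClC(=O)C(=O)Cl
Why: A Vilsmeier-type catalysed acid-chloride formation under neutral, non-hydrogenolytic conditions that leaves the benzyl ether intact.

**Step 5**
Reactants: **5** acid chloride; **6** orsellinic acid (2,4-dihydroxy-6-methylbenzoic acid, 1.5 equiv)
Product: **7** 4-{[4-(benzyloxy)-2-methoxy-6-methylbenzoyl]oxy}-2-hydroxy-6-methylbenzoic acid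
Conditions: NaOH (3.2 equiv), H2O/acetone 1:1, 0 °C; add **5** in acetone dropwise, warm to rt, 3 h; acidify to pH 2 at 0 °C
Reagents that add atoms: none
Why: This is a Fischer-type Schotten–Baumann O-acylation. Proposed new method: In the dianion, the carboxylate is non-nucleophilic (any mixed anhydride is hydrolysed back), the 2-OH stays H-bonded to the carboxylate, and only the 4-phenoxide is acylated. The closest known reaction is acylation of hydroxy-acids with acid chlorides in aqueous alkali, and here it is extended to a hindered, electron-rich acid chloride on an unprotected orsellinate.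

**Step 6**
Reactants: **6** orsellinic acid
Product: **8** benzyl 2,4-dihydroxy-6-methylbenzoate
Conditions: BnBr (1.0 equiv), NaHCO3, DMF, 40 °C
Reagents that add atoms: benzyl bromide, BrCc1ccccc1
Why: Under mild bicarbonate conditions only the carboxylate is alkylated (SN2), not the phenols.

**Step 7**
Reactants: **7**; **8**
Product: **9** benzyl 4-{[4-({4-(benzyloxy)-2-methoxy-6-methylbenzoyl}oxy)-2-hydroxy-6-methylbenzoyl]oxy}-2-hydroxy-6-methylbenzoate (tridepside)
Conditions: TFAA (2 equiv), THF, 0 °C, 1 h; add **8** (1.2 equiv), rt, 16 h
Reagents that add atoms: none (TFAA is a dehydrating activator, not incorporated)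
Why: The Sala–Sargent mixed-anhydride depside coupling works because **7** has no free 4-OH and so cannot oligomerise. **8** acylates only at its unchelated 4-OH.

**Step 8**
Reactants: **9**
Product: **10** umbilicaric acid
Conditions: H2 (1 atm), 10% Pd/C, THF/EtOAc 1:1, rt, 6 h; filter and recrystallise
Reagents that add atoms: none (H2 adds only hydrogen)
Why: Hydrogenolysis cleaves both the benzyl ether and the benzyl ester in one step. Aryl esters, the aryl methyl ether and the phenols are inert, and the target is achiral so no stereochemistry is at risk.

## Compound list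
1 | methyl orsellinate | COC(=O)c1c(C)cc(O)cc1O | starting material
2 | methyl 4-(benzyloxy)-2-hydroxy-6-methylbenzoate | COC(=O)c1c(C)cc(OCc2ccccc2)cc1O | intermediate
3 | methyl 4-(benzyloxy)-2-methoxy-6-methylbenzoate | COC(=O)c1c(C)cc(OCc2ccccc2)cc1OC | intermediate
4 | 4-(benzyloxy)-2-methoxy-6-methylbenzoic acid | COc1cc(OCc2ccccc2)cc(C)c1C(=O)O | intermediate
5 | 4-(benzyloxy)-2-methoxy-6-methylbenzoyl chloride | COc1cc(OCc2ccccc2)cc(C)c1C(=O)Cl | intermediate
6 | orsellinic acid | Cc1cc(O)cc(O)c1C(=O)O | starting material
7 | A–B depside acid (4-O-benzyl) | COc1cc(OCc2ccccc2)cc(C)c1C(=O)Oc1cc(C)c(C(=O)O)c(O)c1 | intermediate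
8 | benzyl orsellinate | Cc1cc(O)cc(O)c1C(=O)OCc1ccccc1 | intermediate
9 | protected tridepside | COc1cc(OCc2ccccc2)cc(C)c1C(=O)Oc1cc(C)c(C(=O)Oc2cc(C)c(C(=O)OCc3ccccc3)c(O)c2)c(O)c1 | intermediate
10 | umbilicaric acid (achiral) | COc1cc(O)cc(C)c1C(=O)Oc1cc(C)c(C(=O)Oc2cc(C)c(C(=O)O)c(O)c2)c(O)c1 | target

## Step count
- Total steps: 8.
- Longest linear sequence: 7 (1→2→3→4→5→7→9→10, with 6 and 8 made in parallel).

## Three steps most likely to fail
1. **Step 5 (aqueous 4-O-acylation of unprotected 6).** Hydrolysis of the hindered acid chloride may compete, or the carboxylate may be acylated. Fallback: use allyl orsellinate as ring B. Acylate its 4-OH with **5** (Et3N/DMAP, CH2Cl2), then remove the allyl ester with Pd(PPh3)4/morpholine to give **7**.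
2. **Step 7 (TFAA coupling of the hindered 2-OH acid).** The 2-OH may be trifluoroacetylated or the coupling may be sluggish. Fallback: reverse the bond-forming order. Couple 4-O-Alloc-orsellinic acid with **8** (Sala–Sargent), remove the Alloc group with Pd(0), then acylate the freed B 4-OH with **5** as in Step 5, followed by Step 8.
3. **Step 3 (hindered methyl ester saponification).** The 2,6-disubstituted ester may hydrolyse incompletely or slowly. Fallback: SN2 dealkylation of **3** with PhSNa or LiI in DMF/pyridine, which attacks the methyl carbon instead of the hindered carbonyl.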